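**Retrosynthetic overview**
1. Last bonds and last ring: the two C–O bonds of the oxirane (C11′–O, C12′–O), made by a hydroxyl-directed threo epoxidation of the (10′S)-allylic alcohol in the fully assembled diol enal.
2. The (Z)-enal: C–O bond formation at the formyl carbon by oxidative 1,3-transposition of a C1 isopropenyl carbinol, which comes from the C1 ring ketone.
3. Ring centres C5 and C6: conjugate methylation of a (4R)-3-alkyl-4-methylcyclohex-2-enone and alkylation of the resulting enolate; the enone comes from (R)-4-methylcyclohexenone by conjugate addition of the side-chain Grignard reagent and dehydrogenation.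
4. Side chain: C4′–C5′ by B-alkyl Suzuki coupling; C7′=C8′ by methylalumination/vinylation of the alkyne obtained by asymmetric propargylation of 3-methylbut-2-enal (sets C10′).
5. Ring order: the cyclohexane first (organocatalytic Michael addition of propanal to methyl vinyl ketone, then aldol condensation; sets C4), the oxirane last.

Assumption: the target is read as drawn, (4R,5R,6S,10′S,11′R) with a Z enal and E alkenes at C3′ and C7′; in the text ring atoms run C1 (alkylidene carbon) to C6 (CH carrying the hydroxypropyl group) and side-chain atoms C1′–C12′ outward from C5, while compound names carry their own systematic locants; TBS = tert-butyldimethylsilyl; chain A = (3E,7E,10S)-10-(TBS-oxy)-4,8,12-trimethyltrideca-3,7,11-trien-1-yl; the (S)-phosphoric acid of step 3 is taken to be the matched one, and the peptide antipode of step 15 is chosen so that it matches the (10′S)-carbinol.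

**Step 1**
Reactants: 1 propanal; 2 methyl vinyl ketone (but-3-en-2-one)
Product: 3 (2R)-2-methyl-5-oxohexanal
Conditions: (S)-2-[methoxy(diphenyl)methyl]pyrrolidine (5 mol %), ethyl 3,4-dihydroxybenzoate (20 mol %), neat, 4 °C
Reagents that add atoms: none
Why: Enamine-catalysed asymmetric Michael addition; the diarylmethyl group shields one face of the (E)-enamine of propanal, so the enone adds to the open face and the methyl-bearing centre (future C4) is set as R.

**Step 2**
Reactants: 3 (2R)-2-methyl-5-oxohexanal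
Product: 5 (4R)-4-methylcyclohex-2-en-1-one, via aldol adduct 4 (not isolated)
Conditions: KOH (0.1 M aq.), n-Bu4NOH (cat.), Et2O/THF, reflux
Reagents that add atoms: none
Why: Intramolecular aldol condensation of the methyl ketone enolate onto the aldehyde closes the six-membered ring; under dilute phase-transfer base the stereocentre, which ends up γ to the carbonyl, is carried through with little erosion.

**Step 3**
Reactants: 6 3-methylbut-2-enal; 7 allenylboronic acid pinacol ester
Product: 8 (4S)-6-methylhept-5-en-1-yn-4-ol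
Conditions: (S)-3,3′-bis(2,4,6-triisopropylphenyl)-1,1′-binaphthyl-2,2′-diyl hydrogen phosphate (5 mol %), 4 Å MS, toluene, −20 °C
Reagents that add atoms: none
Why: Chiral phosphoric acid-catalysed allenylboration (SE2′ propargylation) through a closed six-membered transition state adds 1,2 to the enal and sets the C10′ carbinol as S by catalyst control.

**Step 4**
Reactants: 8 (4S)-6-methylhept-5-en-1-yn-4-ol
Product: 9 tert-butyl(dimethyl){[(4S)-6-methylhept-5-en-1-yn-4-yl]oxy}silane
Conditions: TBSCl, imidazole, DMF, 23 °C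
Reagents that add atoms: tert-butyldimethylsilyl chloride, CC(C)(C)[Si](C)(C)Cl
Why: Silylation of the secondary alcohol (silyl ether formation) masks the allylic carbinol for the organometallic and oxidative steps that follow; the stereocentre is not touched.

**Step 5**
Reactants: 9 tert-butyl(dimethyl){[(4S)-6-methylhept-5-en-1-yn-4-yl]oxy}silane; 10 vinyl bromide
Product: 12 tert-butyl(dimethyl){[(4S,6E)-2,6-dimethylnona-2,6,8-trien-4-yl]oxy}silane, via alkenylalane 11 (not isolated)
Conditions: Me3Al (3 equiv), Cp2ZrCl2 (20 mol %), H2O (1.5 equiv), CH2Cl2, −25 °C; then 10, Pd(PPh3)4 (5 mol %), ZnCl2 (0.5 equiv), THF, 23 °C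
Reagents that add atoms: trimethylaluminium, C[Al](C)C
Why: Zirconium-catalysed syn methylalumination of the terminal alkyne (Negishi carboalumination) puts methyl on the internal and aluminium on the terminal carbon, and the palladium/zinc-catalysed alkenyl–alkenyl coupling (Negishi coupling) goes with retention, fixing C7′=C8′ as E.

**Step 6**
Reactants: 13 5-bromopent-2-yne
Product: 15 (2E)-5-bromo-2-iodopent-2-ene, via alkenylzirconocene 14 (not isolated)
Conditions: Cp2Zr(H)Cl (1.5 equiv), THF, 40 °C; then I2, 0 °C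
Reagents that add atoms: iodine, II
Why: Hydrozirconation adds Zr–H syn with zirconium ending on the less hindered, methyl-bearing alkyne carbon after equilibration, and iodinolysis goes with retention to give the E iodoalkene; the alkyl bromide is inert.

**Step 7**
Reactants: 12 tert-butyl(dimethyl){[(4S,6E)-2,6-dimethylnona-2,6,8-trien-4-yl]oxy}silane; 15 (2E)-5-bromo-2-iodopent-2-ene
Product: 17 {[(4S,6E,10E)-13-bromo-2,6,10-trimethyltrideca-2,6,10-trien-4-yl]oxy}(tert-butyl)dimethylsilane, via alkylborane 16 (not isolated)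
Conditions: 9-BBN (1.1 equiv), THF, 0 → 23 °C; then 15, PdCl2(dppf) (5 mol %), AsPh3 (10 mol %), Cs2CO3, DMF/H2O, 23 °C
Reagents that add atoms: none
Why: 9-BBN adds anti-Markovnikov only to the terminal vinyl group of the diene, and the B-alkyl Suzuki–Miyaura coupling forms C4′–C5′ with retention of the iodoalkene geometry (C3′=C4′ E) while the primary alkyl bromide does not enter oxidative addition.

**Step 8**
Reactants: 17 {[(4S,6E,10E)-13-bromo-2,6,10-trimethyltrideca-2,6,10-trien-4-yl]oxy}(tert-butyl)dimethylsilane; 5 (4R)-4-methylcyclohex-2-en-1-one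
Product: 19 trimethyl{[(3S,4R)-4-methyl-3-(chain A)cyclohex-1-en-1-yl]oxy}silane, via Grignard reagent 18 (not isolated)
Conditions: Mg, THF, 40 °C; then CuBr·SMe2 (10 mol %), Me3SiCl, HMPA, THF, −78 °C, 5 (1.3 equiv); Et3N quench
Reagents that add atoms: chlorotrimethylsilane, C[Si](C)(C)Cl
Why: Copper-catalysed, chlorosilane-accelerated conjugate addition of the Grignard reagent occurs anti to the C4 methyl group and the enolate is captured regiospecifically as the silyl enol ether; the new C3 centre is erased in step 9, so its configuration does not matter.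

**Step 9**
Reactants: 19 trimethyl{[(3S,4R)-4-methyl-3-(chain A)cyclohex-1-en-1-yl]oxy}silane
Product: 20 (4R)-4-methyl-3-(chain A)cyclohex-2-en-1-one
Conditions: Pd(OAc)2 (10 mol %), O2 (1 atm), DMSO, 25 °C
Reagents that add atoms: none
Why: Saegusa–Ito oxidation: the palladium enolate from the silyl enol ether undergoes β-hydride elimination towards C3 only, giving the enone with the side chain on the β-carbon; the neutral conditions leave the γ-stereocentre C4 and the trisubstituted alkenes alone.

**Step 10**
Reactants: 21 3-{[tert-butyl(dimethyl)silyl]oxy}propan-1-ol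
Product: 22 3-{[tert-butyl(dimethyl)silyl]oxy}propyl trifluoromethanesulfonate
Conditions: Tf2O, 2,6-lutidine, CH2Cl2, −78 °C; used at once
Reagents that add atoms: trifluoromethanesulfonic anhydride, FC(F)(F)S(=O)(=O)OS(=O)(=O)C(F)(F)F
Why: O-Sulfonylation of the primary alcohol gives the very reactive primary triflate needed to alkylate a hindered enolate; it is used cold without purification.

**Step 11**
Reactants: 20 (4R)-4-methyl-3-(chain A)cyclohex-2-en-1-one; 22 3-{[tert-butyl(dimethyl)silyl]oxy}propyl trifluoromethanesulfonate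
Product: 24 (2S,3R,4R)-2-[3-(TBS-oxy)propyl]-3,4-dimethyl-3-(chain A)cyclohexan-1-one, via lithium enolate 23 (not isolated)
Conditions: Me2CuLi (1.3 equiv), Et2O, −40 → 0 °C; then THF, 22 (2 equiv), −78 → −30 °C
Reagents that add atoms: lithium dimethylcuprate, [Li+].C[Cu-]C
Why: Conjugate addition–enolate alkylation: the Gilman reagent attacks C5 axially anti to the pseudoaxial C4 methyl (new methyl trans to the C4 methyl, side chain cis), and the lithium enolate is C-alkylated at C6 along the axial trajectory anti to the axial C5 side chain, the opposite axial approach being blocked by a 1,3-diaxial C4 methyl in the other half-chair.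

**Step 12**
Reactants: 24 (2S,3R,4R)-2-[3-(TBS-oxy)propyl]-3,4-dimethyl-3-(chain A)cyclohexan-1-one; 25 isopropenylmagnesium bromide, CH2=C(CH3)MgBr
Product: 26 (2S,3R,4R)-2-[3-(TBS-oxy)propyl]-3,4-dimethyl-1-(prop-1-en-2-yl)-3-(chain A)cyclohexan-1-ol (C1 epimers)
Conditions: CeCl3 (anhydrous, 3 equiv), 25 (3 equiv), THF, −78 → 0 °C
Reagents that add atoms: none
Why: The organocerium reagent formed from the Grignard reagent and CeCl3 is nucleophilic but barely basic, so it adds 1,2 to the hindered, enolisable ketone without epimerising C6; the new carbinol centre is lost in step 13.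

**Step 13**
Reactants: 26 (2S,3R,4R)-2-[3-(TBS-oxy)propyl]-3,4-dimethyl-1-(prop-1-en-2-yl)-3-(chain A)cyclohexan-1-ol
Product: 28 (2Z)-2-{(2S,3R,4R)-2-[3-(TBS-oxy)propyl]-3,4-dimethyl-3-(chain A)cyclohexylidene}propanal, via allylic chromate ester 27 (not isolated)
Conditions: [C5H5NH][CrO3Cl] (pyridinium chlorochromate, 3 equiv), NaOAc, 4 Å MS, CH2Cl2, 23 °C
Reagents that add atoms: pyridinium chlorochromate, [O-][Cr](=O)(=O)Cl.c1cc[nH+]cc1
Why: Babler–Dauben oxidative transposition: the tertiary chromate ester undergoes a [3,3] shift that forms the new C–O bond at the former =CH2 terminus and the primary chromate is then oxidised to the aldehyde; the chair transition state with the α-methyl turned to the unbranched C2 methylene and the smaller CH2 terminus turned to the branched C6 gives the Z enal, which is also expected to be the less strained isomer.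

**Step 14**
Reactants: 28 (2Z)-2-{(2S,3R,4R)-2-[3-(TBS-oxy)propyl]-3,4-dimethyl-3-(chain A)cyclohexylidene}propanal
Product: 29 (2Z)-2-{(2S,3R,4R)-3-[(3E,7E,10S)-10-hydroxy-4,8,12-trimethyltrideca-3,7,11-trien-1-yl]-2-(3-hydroxypropyl)-3,4-dimethylcyclohexylidene}propanal
Conditions: Bu4NF (3 equiv), AcOH (3 equiv), THF, 0 → 23 °C
Reagents that add atoms: none
Why: Fluoride cleaves both silyl ethers (desilylation driven by Si–F bond formation); buffering with acetic acid prevents epimerisation of C6 through the dienolate of the enal.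

**Step 15**
Reactants: 29 (2Z)-2-{(2S,3R,4R)-3-[(3E,7E,10S)-10-hydroxy-4,8,12-trimethyltrideca-3,7,11-trien-1-yl]-2-(3-hydroxypropyl)-3,4-dimethylcyclohexylidene}propanal
Product: 30 (2Z)-2-{(2S,3R,4R)-3-[(3E,7E,10S)-10-[(2R)-3,3-dimethyloxiran-2-yl]-10-hydroxy-4,8-dimethyldeca-3,7-dien-1-yl]-2-(3-hydroxypropyl)-3,4-dimethylcyclohexylidene}propanal
Conditions: the matched enantiomer of Boc-Asp-Pro-Asn(Trt)-Phe-OMe (10 mol %; Phe opposite in configuration to the other three residues), N,N′-diisopropylcarbodiimide (1.5 equiv), 30% aq. H2O2 (2 equiv), HOBt (10 mol %), DMAP (10 mol %), CH2Cl2, 4 °C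
Reagents that add atoms: hydrogen peroxide, OO
Why: Proposed new method: hydroxyl-directed, peptide-embedded peracid epoxidation of a cis-substituted secondary allylic alcohol inside a polyene, a substrate class on which it has not been shown; the carbodiimide and H2O2 turn the aspartate side chain transiently into a peracid, the C10′ hydroxyl hydrogen-bonds to the β-turn backbone so that only the neighbouring C11′=C12′ bond is within reach (the two remote trisubstituted alkenes, the electron-poor enal alkene and the primary alcohol are not), allylic 1,3-strain from the cis methyl holds the carbinol hydrogen in the alkene plane, and the wide O–C–C=C angle of a peracid transition state then delivers oxygen to the face bearing the hydroxyl, giving the threo (10′S,11′R) epoxy alcohol, while the catalyst chirality is matched to the (S)-carbinol so the minor C10′ epimer is left behind; the closest known reaction types are aspartyl-peptide peracid catalysis for hydroxyl-directed site-selective epoxidation of primary allylic alcohols in polyenes and the threo-selective Henbest-type peracid epoxidation of cis-substituted secondary allylic alcohols.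

**Compound list**
1 | propanal | CCC=O | starting material
2 | methyl vinyl ketone (but-3-en-2-one) | CC(=O)C=C | starting material
3 | (2R)-2-methyl-5-oxohexanal | O=C[C@H](C)CCC(C)=O | intermediate
4 | (4R)-3-hydroxy-4-methylcyclohexan-1-one, aldol adduct, C3 epimers (not isolated) | O=C1CC(O)[C@H](C)CC1 | intermediate
5 | (4R)-4-methylcyclohex-2-en-1-one | O=C1C=C[C@H](C)CC1 | intermediate
6 | 3-methylbut-2-enal | CC(C)=CC=O | starting material
7 | allenylboronic acid pinacol ester | C=C=CB1OC(C)(C)C(C)(C)O1 | starting material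
8 | (4S)-6-methylhept-5-en-1-yn-4-ol | C#CC[C@H](O)C=C(C)C | intermediate
9 | tert-butyl(dimethyl){[(4S)-6-methylhept-5-en-1-yn-4-yl]oxy}silane | C#CC[C@H](O[Si](C)(C)C(C)(C)C)C=C(C)C | intermediate
10 | vinyl bromide (bromoethene) | C=CBr | starting material
11 | [(1E,4S)-4-(TBS-oxy)-2,6-dimethylhepta-1,5-dien-1-yl]dimethylaluminium, alkenylalane (not isolated) | C[Al](C)/C=C(\C)C[C@H](O[Si](C)(C)C(C)(C)C)C=C(C)C | intermediate
12 | tert-butyl(dimethyl){[(4S,6E)-2,6-dimethylnona-2,6,8-trien-4-yl]oxy}silane | C=C/C=C(\C)C[C@H](O[Si](C)(C)C(C)(C)C)C=C(C)C | intermediate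
13 | 5-bromopent-2-yne | CC#CCCBr | starting material
14 | [(2E)-5-bromopent-2-en-2-yl]chloridobis(cyclopentadienyl)zirconium, alkenylzirconocene (not isolated) | C/C(=C\CCBr)[Zr](Cl)(C1C=CC=C1)C1C=CC=C1 | intermediate
15 | (2E)-5-bromo-2-iodopent-2-ene | C/C(I)=C\CCBr | intermediate
16 | 9-[(3E,6S)-6-(TBS-oxy)-4,8-dimethylnona-3,7-dien-1-yl]-9-borabicyclo[3.3.1]nonane, alkylborane (not isolated) | B1(CC/C=C(\C)C[C@H](O[Si](C)(C)C(C)(C)C)C=C(C)C)C2CCCC1CCC2 | intermediate
17 | {[(4S,6E,10E)-13-bromo-2,6,10-trimethyltrideca-2,6,10-trien-4-yl]oxy}(tert-butyl)dimethylsilane | BrCC/C=C(\C)CC/C=C(\C)C[C@H](O[Si](C)(C)C(C)(C)C)C=C(C)C | intermediate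
18 | (chain A)magnesium bromide, Grignard reagent (not isolated) | Br[Mg]CC/C=C(\C)CC/C=C(\C)C[C@H](O[Si](C)(C)C(C)(C)C)C=C(C)C | intermediate
19 | trimethyl{[(3S,4R)-4-methyl-3-(chain A)cyclohex-1-en-1-yl]oxy}silane | C[Si](C)(C)OC1=C[C@@H](CC/C=C(\C)CC/C=C(\C)C[C@H](O[Si](C)(C)C(C)(C)C)C=C(C)C)[C@H](C)CC1 | intermediate
20 | (4R)-4-methyl-3-(chain A)cyclohex-2-en-1-one | O=C1C=C(CC/C=C(\C)CC/C=C(\C)C[C@H](O[Si](C)(C)C(C)(C)C)C=C(C)C)[C@H](C)CC1 | intermediate
21 | 3-{[tert-butyl(dimethyl)silyl]oxy}propan-1-ol | CC(C)(C)[Si](C)(C)OCCCO | starting material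
22 | 3-{[tert-butyl(dimethyl)silyl]oxy}propyl trifluoromethanesulfonate | CC(C)(C)[Si](C)(C)OCCCOS(=O)(=O)C(F)(F)F | intermediate
23 | lithium (3R,4R)-3,4-dimethyl-3-(chain A)cyclohex-1-en-1-olate, lithium enolate (not isolated) | [Li]OC1=C[C@](C)(CC/C=C(\C)CC/C=C(\C)C[C@H](O[Si](C)(C)C(C)(C)C)C=C(C)C)[C@H](C)CC1 | intermediate
24 | (2S,3R,4R)-2-[3-(TBS-oxy)propyl]-3,4-dimethyl-3-(chain A)cyclohexan-1-one | O=C1[C@@H](CCCO[Si](C)(C)C(C)(C)C)[C@](C)(CC/C=C(\C)CC/C=C(\C)C[C@H](O[Si](C)(C)C(C)(C)C)C=C(C)C)[C@H](C)CC1 | intermediate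
25 | isopropenylmagnesium bromide, CH2=C(CH3)MgBr | C=C(C)[Mg]Br | starting material
26 | (2S,3R,4R)-2-[3-(TBS-oxy)propyl]-3,4-dimethyl-1-(prop-1-en-2-yl)-3-(chain A)cyclohexan-1-ol, C1 epimers | C=C(C)C1(O)[C@@H](CCCO[Si](C)(C)C(C)(C)C)[C@](C)(CC/C=C(\C)CC/C=C(\C)C[C@H](O[Si](C)(C)C(C)(C)C)C=C(C)C)[C@H](C)CC1 | intermediate
27 | (2Z)-2-{(2S,3R,4R)-2-[3-(TBS-oxy)propyl]-3,4-dimethyl-3-(chain A)cyclohexylidene}propyl hydrogen chromate, allylic chromate ester (not isolated) | C/C(CO[Cr](=O)(=O)O)=C1\CC[C@@H](C)[C@@](C)(CC/C=C(\C)CC/C=C(\C)C[C@H](O[Si](C)(C)C(C)(C)C)C=C(C)C)[C@@H]1CCCO[Si](C)(C)C(C)(C)C | intermediate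
28 | (2Z)-2-{(2S,3R,4R)-2-[3-(TBS-oxy)propyl]-3,4-dimethyl-3-(chain A)cyclohexylidene}propanal | C/C(C=O)=C1\CC[C@@H](C)[C@@](C)(CC/C=C(\C)CC/C=C(\C)C[C@H](O[Si](C)(C)C(C)(C)C)C=C(C)C)[C@@H]1CCCO[Si](C)(C)C(C)(C)C | intermediate
29 | (2Z)-2-{(2S,3R,4R)-3-[(3E,7E,10S)-10-hydroxy-4,8,12-trimethyltrideca-3,7,11-trien-1-yl]-2-(3-hydroxypropyl)-3,4-dimethylcyclohexylidene}propanal | C/C(C=O)=C1\CC[C@@H](C)[C@@](C)(CC/C=C(\C)CC/C=C(\C)C[C@H](O)C=C(C)C)[C@@H]1CCCO | intermediate
30 | (2Z)-2-{(2S,3R,4R)-3-[(3E,7E,10S)-10-[(2R)-3,3-dimethyloxiran-2-yl]-10-hydroxy-4,8-dimethyldeca-3,7-dien-1-yl]-2-(3-hydroxypropyl)-3,4-dimethylcyclohexylidene}propanal (CNP0208461.1) | C/C(C=O)=C1\CC[C@@H](C)[C@@](C)(CC/C=C(\C)CC/C=C(\C)C[C@H](O)[C@H]2OC2(C)C)[C@@H]1CCCO | target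

**Step count and risks**

Total step count: 15. Longest linear sequence: 11 steps (steps 3, 4, 5, 7, 8, 9, 11, 12, 13, 14, 15, from 3-methylbut-2-enal).

Step 11 (conjugate methylation and enolate alkylation). The enolate carbon sits next to a quaternary centre, the triflate may alkylate on oxygen, and the C6 epimer may form. The fallback sets out from enone 20. The same Me2CuLi addition is run but the enolate is trapped with the soft, C-selective allyl bromide (HMPA, −78 → 0 °C) to give the allyl ketone (2S,3R,4R)-3,4-dimethyl-2-(prop-2-en-1-yl)-3-(chain A)cyclohexan-1-one F1. 9-BBN (THF, 0 °C), which touches only the terminal alkene, followed by NaBO3·4H2O gives the keto alcohol (2S,3R,4R)-2-(3-hydroxypropyl)-3,4-dimethyl-3-(chain A)cyclohexan-1-one F2. TBSCl/imidazole (DMF) then returns to the route at ketone 24.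

Step 13 (oxidative transposition). Possible failures are an E/Z mixture at the tetrasubstituted enal, acid-triggered cyclisation of the allylic cation onto the polyene, and a slow reaction of the hindered carbinol. The fallback sets out from carbinol 26 and avoids chromium. SOCl2/pyridine (Et2O, −10 °C) rearranges the tertiary alcohol by SNi′ to the primary (Z)-allylic chloride tert-butyl{3-[(1S,2R,3R,6Z)-6-(1-chloropropan-2-ylidene)-2,3-dimethyl-2-(chain A)cyclohexyl]propoxy}dimethylsilane F3. Me3NO (DMSO, 23 °C; amine N-oxide oxidation of the allylic halide) converts it to the aldehyde, coming back at enal 28. Any E isomer is equilibrated with catalytic I2.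

Step 15 (proposed new epoxidation). The peptide may not single out the C11′=C12′ bond, may give a poor threo/erythro ratio, or the peracid may attack the aldehyde. The fallback sets out from diol enal 29 and arrives directly at target 30 by known chemistry of a different kind. Instead of an organocatalytic, hydrogen-bond-delivered peracid it uses a metal-alkoxide-templated peroxide transfer under substrate control only: Ti(OiPr)4 (1.2 equiv), anhydrous t-BuOOH, 4 Å MS, CH2Cl2, −20 °C, no chiral ligand. Cis-substituted secondary allylic alcohols are known to give the threo epoxy alcohol under these conditions (about 9:1), and the allylic alkene reacts far faster than homoallylic or isolated ones. The minor diastereomers are removed by chromatography. New compounds: none F0.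

**Further compounds**
F1 | step 11 | (2S,3R,4R)-3,4-dimethyl-2-(prop-2-en-1-yl)-3-(chain A)cyclohexan-1-one | O=C1[C@@H](CC=C)[C@](C)(CC/C=C(\C)CC/C=C(\C)C[C@H](O[Si](C)(C)C(C)(C)C)C=C(C)C)[C@H](C)CC1
F2 | step 11 | (2S,3R,4R)-2-(3-hydroxypropyl)-3,4-dimethyl-3-(chain A)cyclohexan-1-one | O=C1[C@@H](CCCO)[C@](C)(CC/C=C(\C)CC/C=C(\C)C[C@H](O[Si](C)(C)C(C)(C)C)C=C(C)C)[C@H](C)CC1
F3 | step 13 | tert-butyl{3-[(1S,2R,3R,6Z)-6-(1-chloropropan-2-ylidene)-2,3-dimethyl-2-(chain A)cyclohexyl]propoxy}dimethylsilane | C/C(CCl)=C1\CC[C@@H](C)[C@@](C)(CC/C=C(\C)CC/C=C(\C)C[C@H](O[Si](C)(C)C(C)(C)C)C=C(C)C)[C@@H]1CCCO[Si](C)(C)C(C)(C)C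
F0 | step 15 | none | none
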